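The decalin is disconnected across ring B into two three-carbon units, C5–C6–C7 and C8–C9–C10 (labdane numbering), so that the ring-fusion bond C5–C10 and the C7–C8 bond are made together. In a single base-mediated cascade an open-chain keto enoate undergoes intramolecular Michael addition (C10 enolate to C5, closing ring A) and then Claisen condensation (C8 onto the C7 ester, closing ring B). The step exploits the 1,3-relationship of C8 and C10 across C9: a temporary C9 ketone activates both and later accepts the side chain. The C2 silyloxy stereocentre controls the trans ring fusion and absolute configuration; C2 itself is inverted late.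

Key step: step 8

Remark: labdane numbering (C1–C20) is used for the atoms of all intermediates, and methyl 3,3-dimethylpent-4-enoate, pentan-3-one, methyl acrylate and (2E)-3-methylpent-2-en-4-yn-1-ol are taken as commercial.

Step 1
Reactants: 1 methyl 3,3-dimethylpent-4-enoate
Product: 2 3,3-dimethylpent-4-enal
Conditions: i-Bu2AlH (1.05 equiv), CH2Cl2, −78 °C; aq. Rochelle salt
Reagents that add atoms: none
Why: Partial ester reduction (DIBAL reduction) should stop at the aldehyde because the tetrahedral aluminium hemiacetal is stable at −78 °C; the isolated vinyl group is inert.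

Step 2
Reactants: 2 3,3-dimethylpent-4-enal
Product: 3 rac-2-(2,2-dimethylbut-3-en-1-yl)oxirane
Conditions: Me3S+ I−, NaH, DMSO/THF, 0 °C → rt
Reagents that add atoms: trimethylsulfonium iodide, C[S+](C)C.[I-]
Why: Corey–Chaykovsky epoxidation: dimethylsulfonium methylide adds to the aldehyde and the betaine closes to the terminal epoxide, whose new CH2 becomes C1.

Step 3
Reactants: 3 rac-2-(2,2-dimethylbut-3-en-1-yl)oxirane
Product: 4 (2R)-2-(2,2-dimethylbut-3-en-1-yl)oxirane
Conditions: (R,R)-(salen)Co(OAc) (0.5 mol %; salen = N,N′-bis(3,5-di-tert-butylsalicylidene)cyclohexane-1,2-diamine dianion), H2O (0.55 equiv), THF, 0 °C → rt; distillation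
Reagents that add atoms: none
Why: Jacobsen hydrolytic kinetic resolution: the (R,R) catalyst should hydrolyse the (S)-epoxide selectively and leave the (R)-epoxide, which fixes the future C2 stereocentre.

Step 4
Reactants: 5 pentan-3-one
Product: 6 pentan-3-one N,N-dimethylhydrazone
Conditions: Me2NNH2, AcOH (cat.), EtOH, reflux
Reagents that add atoms: N,N-dimethylhydrazine, CN(C)N
Why: Hydrazone formation by condensation gives the azaenolate precursor; the ketone is symmetric, so no regiochemical question arises.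

Step 5
Reactants: 6 pentan-3-one N,N-dimethylhydrazone; 4 (2R)-2-(2,2-dimethylbut-3-en-1-yl)oxirane
Product: 9 (6S)-6-hydroxy-4,8,8-trimethyldec-9-en-3-one, via lithiated hydrazone 7 (not isolated), via alkoxide hydrazone 8 (not isolated)
Conditions: LiN(iPr)2, THF, 0 °C; then 4, 0 °C → rt; H2O; then sat. aq. oxalic acid, Et2O, rt
Reagents that add atoms: water, O
Why: Corey–Enders azaenolate alkylation: the azaenolate opens the epoxide at its CH2 carbon (SN2, C1–C10 bond) without touching the carbinol centre, and mild acid hydrolysis returns the ketone; the new 4-centre (C10) forms as an epimer mixture, which is harmless because it is enolised in step 8.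

Step 6
Reactants: 9 (6S)-6-hydroxy-4,8,8-trimethyldec-9-en-3-one
Product: 10 (6S)-6-[(tert-butyldiphenylsilyl)oxy]-4,8,8-trimethyldec-9-en-3-one
Conditions: TBDPSCl, imidazole, DMAP (cat.), DMF, rt → 40 °C
Reagents that add atoms: tert-butyl(chloro)diphenylsilane, CC(C)(C)[Si](Cl)(c1ccccc1)c1ccccc1
Why: Silylation of the secondary alcohol; the bulky TBDPS ether should survive alkoxide, dilute acid and organolithium in later steps and serves as the stereocontrol element in step 8.

Step 7
Reactants: 10 (6S)-6-[(tert-butyldiphenylsilyl)oxy]-4,8,8-trimethyldec-9-en-3-one; 11 methyl acrylate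
Product: 12 methyl (2E,6S)-6-[(tert-butyldiphenylsilyl)oxy]-4,4,8-trimethyl-9-oxoundec-2-enoate
Conditions: second-generation Hoveyda–Grubbs catalyst (5 mol %), 11 (5 equiv), toluene, 80 °C
Reagents that add atoms: none
Why: Olefin cross-metathesis between the hindered vinyl group and the electron-poor acrylate should favour the cross product and the E-enoate; it supplies C6 and C7.

Step 8
Reactants: 12 methyl (2E,6S)-6-[(tert-butyldiphenylsilyl)oxy]-4,4,8-trimethyl-9-oxoundec-2-enoate
Product: 14 (4aR,7R,8aR)-7-[(tert-butyldiphenylsilyl)oxy]-2,5,5,8a-tetramethyl-4a,5,6,7,8,8a-hexahydronaphthalene-1,3(2H,4H)-dione, via Michael adduct 13 (not isolated)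
Conditions: KOtBu (2.5 equiv), THF/t-BuOH (5:1), 0.01 M, 0 → 45 °C; then 1 M HCl
Reagents that add atoms: none
Why: tert-Butoxide reversibly forms the more substituted ketone enolate (C10), which adds to C5 of the E-enoate (intramolecular Michael addition, 6-(enolexo)-exo-trig, ring A); the only enolate left in adduct 13 (C8) then attacks the C7 ester (Claisen/Dieckmann condensation, 6-(enolendo)-exo-trig, ring B), and deprotonation of the resulting 2-methyl-1,3-dione pulls both equilibria forward. The closest known reaction type is the consecutive Michael–Claisen synthesis of cyclohexane-1,3-diones from ketones and acrylates, here with the Michael step made intramolecular. C5 and C10 are created in a chair-like transition state in which the bulky C2 silyloxy group is equatorial, since an axial position would be syn-diaxial to a C4 methyl group and to the axial C10 substituent, so the (6S) carbinol centre of 12 dictates the absolute configuration (5R,10R). At C10 the planar enolate unit (C9) should take the equatorial site and the C20 methyl group the axial one, because the stereoelectronically fixed enolate plane would drive its ethyl or oxygen substituent into the axial C4 methyl group if it were axial; this makes C6 and C9 trans and the ring fusion trans. The step needs chemoselectivity for the C10 enolate and for intramolecular reaction: the C8 enolate can reach the enoate only through eight- or ten-membered rings before ring A exists, and high dilution suppresses intermolecular addition; the C8 centre is lost on enolisation.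

Step 9
Reactants: 14 (4aR,7R,8aR)-7-[(tert-butyldiphenylsilyl)oxy]-2,5,5,8a-tetramethyl-4a,5,6,7,8,8a-hexahydronaphthalene-1,3(2H,4H)-dione
Product: 15 (4aR,7R,8aR)-7-[(tert-butyldiphenylsilyl)oxy]-3-methoxy-2,5,5,8a-tetramethyl-4a,5,6,7,8,8a-hexahydronaphthalen-1(4H)-one
Conditions: MeOH, HC(OMe)3, camphorsulfonic acid (cat.), rt
Reagents that add atoms: methanol, CO
Why: Acid-catalysed enol etherification of a 1,3-dione under equilibrating conditions: methanol should attack the less hindered C7 carbonyl, so the C9 carbonyl next to the quaternary C10 stays as the ketone, as is usual for 2-methyl-4,4-disubstituted cyclohexane-1,3-diones.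

Step 10
Reactants: 16 (2E)-3-methylpent-2-en-4-yn-1-ol
Product: 17 tert-butyl{[(2E)-3-methylpent-2-en-4-yn-1-yl]oxy}diphenylsilane
Conditions: TBDPSCl, imidazole, CH2Cl2, rt
Reagents that add atoms: tert-butyl(chloro)diphenylsilane, CC(C)(C)[Si](Cl)(c1ccccc1)c1ccccc1
Why: Silyl protection of the primary allylic alcohol (the later C15 oxygen) with the same acid- and base-stable group used at C2, so that both are removed together.

Step 11
Reactants: 17 tert-butyl{[(2E)-3-methylpent-2-en-4-yn-1-yl]oxy}diphenylsilane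
Product: 18 tert-butyl{[(2E)-3-methylpenta-2,4-dien-1-yl]oxy}diphenylsilane
Conditions: H2 (1 atm), Pd/CaCO3 poisoned with Pb(OAc)2, quinoline, hexane, rt
Reagents that add atoms: none
Why: Lindlar semi-hydrogenation should stop at the vinyl group and leave the trisubstituted E double bond (C13=C14) unchanged.

Step 12
Reactants: 18 tert-butyl{[(2E)-3-methylpenta-2,4-dien-1-yl]oxy}diphenylsilane
Product: 20 tert-butyl{[(2E)-5-iodo-3-methylpent-2-en-1-yl]oxy}diphenylsilane, via alkylborane 19 (not isolated)
Conditions: 9-BBN, THF, 0 °C → rt; then NaOMe, MeOH, I2, 0 °C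
Reagents that add atoms: iodine, II
Why: Anti-Markovnikov hydroboration of the monosubstituted diene terminus by the bulky borane, then Brown iodinolysis of the primary B-alkyl group, should give the homoallylic iodide with the trisubstituted alkene intact.

Step 13
Reactants: 20 tert-butyl{[(2E)-5-iodo-3-methylpent-2-en-1-yl]oxy}diphenylsilane; 15 (4aR,7R,8aR)-7-[(tert-butyldiphenylsilyl)oxy]-3-methoxy-2,5,5,8a-tetramethyl-4a,5,6,7,8,8a-hexahydronaphthalen-1(4H)-one
Product: 23 (2R,5R,10R,13E)-2,15-bis[(tert-butyldiphenylsilyl)oxy]labda-8,13-dien-7-one, via organolithium 21 (not isolated), via carbinol adduct 22 (not isolated)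
Conditions: 20, t-BuLi (2.1 equiv), Et2O/pentane, −78 °C; then 15, THF, −78 → 0 °C; then 0.5 M HCl, THF, 0 °C
Reagents that add atoms: water, O
Why: Stork–Danheiser transposition: iodine–lithium exchange gives the primary alkyllithium, which adds 1,2 to the C9 carbonyl (no α-hydrogen), and acid hydrolysis of the β-hydroxy enol ether with loss of water and methanol gives the enone with the C7 ketone, the C8=C9 double bond and the complete side chain on C9.

Step 14
Reactants: 23 (2R,5R,10R,13E)-2,15-bis[(tert-butyldiphenylsilyl)oxy]labda-8,13-dien-7-one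
Product: 24 (2R,5R,7R,10R,13E)-2,15-bis[(tert-butyldiphenylsilyl)oxy]labda-8,13-dien-7-ol
Conditions: NaBH4, CeCl3·7H2O, MeOH/THF, −40 °C
Reagents that add atoms: none
Why: Luche 1,2-reduction: axial delivery of hydride on the face opposite the angular C20 methyl group should give the pseudo-equatorial (7R) allylic alcohol, with the hydroxyl cis to C20.

Step 15
Reactants: 24 (2R,5R,7R,10R,13E)-2,15-bis[(tert-butyldiphenylsilyl)oxy]labda-8,13-dien-7-ol
Product: 27 (2R,5R,9R,10R,13E)-2,15-bis[(tert-butyldiphenylsilyl)oxy]labda-7,13-diene, via sulfonylhydrazine 25 (not isolated), via allylic diazene 26 (not isolated)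
Conditions: PPh3, DEAD, 2-nitrobenzenesulfonohydrazide (NBSH), N-methylmorpholine, −30 → 23 °C
Reagents that add atoms: none
Why: Myers reductive 1,3-transposition: Mitsunobu displacement by NBSH inverts C7, loss of the sulfinic acid gives the allylic diazene, and its retro-ene loss of N2 delivers hydrogen suprafacially to C9 on the face trans to C20, which sets C9 (side chain equatorial, cis to C20) and places the double bond at C7=C8.

Step 16
Reactants: 27 (2R,5R,9R,10R,13E)-2,15-bis[(tert-butyldiphenylsilyl)oxy]labda-7,13-diene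
Product: 28 (2R,5R,9R,10R,13E)-labda-7,13-diene-2,15-diol
Conditions: Bu4NF (3 equiv), THF, 50 °C
Reagents that add atoms: none
Why: Fluoride-induced desilylation removes both TBDPS ethers in one operation; no other group is fluoride-sensitive.

Step 17
Reactants: 28 (2R,5R,9R,10R,13E)-labda-7,13-diene-2,15-diol
Product: 29 (5R,9R,10R,13E)-2-oxolabda-7,13-dien-15-al
Conditions: Dess–Martin periodinane (2.5 equiv), NaHCO3, CH2Cl2, 0 °C → rt
Reagents that add atoms: none
Why: Dess–Martin oxidation converts the equatorial C2 alcohol into the ketone (erasing the wrong C2 configuration) and the allylic alcohol into the E-enal under buffered conditions that should not isomerise either double bond.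

Step 18
Reactants: 29 (5R,9R,10R,13E)-2-oxolabda-7,13-dien-15-al
Product: 30 (2S,5R,9R,10R,13E)-labda-7,13-diene-2,15-diol
Conditions: NaBH4, CeCl3·7H2O, MeOH, −20 → 0 °C
Reagents that add atoms: none
Why: Luche reduction: the two syn-axial methyl groups on C4 and C10 block axial hydride delivery to the C2 ketone, so hydride should enter from the equatorial side and give the axial (2S) alcohol cis to C20, while 1,2-reduction of the enal returns the E-allylic alcohol.

Step 19
Reactants: 30 (2S,5R,9R,10R,13E)-labda-7,13-diene-2,15-diol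
Product: 31 (2S,5R,9R,10R,13E)-labda-7,13-diene-2,15-diyl diacetate
Conditions: Ac2O, pyridine, DMAP (cat.), CH2Cl2, 40 °C
Reagents that add atoms: acetic anhydride, CC(=O)OC(C)=O
Why: DMAP-catalysed acetylation esterifies the primary allylic alcohol and, with gentle heating, the hindered axial C2 alcohol, giving the target without touching any stereocentre.

Compound list
1 | methyl 3,3-dimethylpent-4-enoate | COC(=O)CC(C)(C)C=C | starting material
2 | 3,3-dimethylpent-4-enal | O=CCC(C)(C)C=C | intermediate
3 | rac-2-(2,2-dimethylbut-3-en-1-yl)oxirane | C=CC(C)(C)CC1CO1 | intermediate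
4 | (2R)-2-(2,2-dimethylbut-3-en-1-yl)oxirane | C=CC(C)(C)C[C@@H]1CO1 | intermediate
5 | pentan-3-one | CCC(=O)CC | starting material
6 | pentan-3-one N,N-dimethylhydrazone | CCC(CC)=NN(C)C | intermediate
7 | lithium azaenolate of pentan-3-one N,N-dimethylhydrazone | CC=C(CC)N([Li])N(C)C | intermediate
8 | lithium alkoxide of (6S)-6-hydroxy-4,8,8-trimethyldec-9-en-3-one N,N-dimethylhydrazone (4-epimers) | C=CC(C)(C)C[C@@H](O[Li])CC(C)C(CC)=NN(C)C | intermediate
9 | (6S)-6-hydroxy-4,8,8-trimethyldec-9-en-3-one (4-epimers) | C=CC(C)(C)C[C@@H](O)CC(C)C(=O)CC | intermediate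
10 | (6S)-6-[(tert-butyldiphenylsilyl)oxy]-4,8,8-trimethyldec-9-en-3-one (4-epimers) | C=CC(C)(C)C[C@@H](O[Si](c1ccccc1)(c1ccccc1)C(C)(C)C)CC(C)C(=O)CC | intermediate
11 | methyl acrylate (methyl prop-2-enoate) | C=CC(=O)OC | starting material
12 | methyl (2E,6S)-6-[(tert-butyldiphenylsilyl)oxy]-4,4,8-trimethyl-9-oxoundec-2-enoate (8-epimers) | COC(=O)/C=C/C(C)(C)C[C@@H](O[Si](c1ccccc1)(c1ccccc1)C(C)(C)C)CC(C)C(=O)CC | intermediate
13 | methyl 2-[(1R,2R,4R)-4-[(tert-butyldiphenylsilyl)oxy]-2,6,6-trimethyl-2-propanoylcyclohexyl]acetate | CCC(=O)[C@]1(C)C[C@H](O[Si](c2ccccc2)(c2ccccc2)C(C)(C)C)CC(C)(C)[C@H]1CC(=O)OC | intermediate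
14 | (4aR,7R,8aR)-7-[(tert-butyldiphenylsilyl)oxy]-2,5,5,8a-tetramethyl-4a,5,6,7,8,8a-hexahydronaphthalene-1,3(2H,4H)-dione (trans-fused, silyloxy equatorial, C2 of the ring enolised) | O=C1C(C)C(=O)C[C@@H]2C(C)(C)C[C@@H](O[Si](c3ccccc3)(c3ccccc3)C(C)(C)C)C[C@@]12C | intermediate
15 | (4aR,7R,8aR)-7-[(tert-butyldiphenylsilyl)oxy]-3-methoxy-2,5,5,8a-tetramethyl-4a,5,6,7,8,8a-hexahydronaphthalen-1(4H)-one | O=C1C(C)=C(OC)C[C@@H]2C(C)(C)C[C@@H](O[Si](c3ccccc3)(c3ccccc3)C(C)(C)C)C[C@@]12C | intermediate
16 | (2E)-3-methylpent-2-en-4-yn-1-ol | OC/C=C(\C)C#C | starting material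
17 | tert-butyl{[(2E)-3-methylpent-2-en-4-yn-1-yl]oxy}diphenylsilane | CC(C)(C)[Si](c1ccccc1)(c1ccccc1)OC/C=C(\C)C#C | intermediate
18 | tert-butyl{[(2E)-3-methylpenta-2,4-dien-1-yl]oxy}diphenylsilane | CC(C)(C)[Si](c1ccccc1)(c1ccccc1)OC/C=C(\C)C=C | intermediate
19 | 9-{(3E)-5-[(tert-butyldiphenylsilyl)oxy]-3-methylpent-3-en-1-yl}-9-borabicyclo[3.3.1]nonane | CC(C)(C)[Si](c1ccccc1)(c1ccccc1)OC/C=C(\C)CCB1C2CCCC1CCC2 | intermediate
20 | tert-butyl{[(2E)-5-iodo-3-methylpent-2-en-1-yl]oxy}diphenylsilane | CC(C)(C)[Si](c1ccccc1)(c1ccccc1)OC/C=C(\C)CCI | intermediate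
21 | {(3E)-5-[(tert-butyldiphenylsilyl)oxy]-3-methylpent-3-en-1-yl}lithium | CC(C)(C)[Si](c1ccccc1)(c1ccccc1)OC/C=C(\C)CC[Li] | intermediate
22 | lithium alkoxide of (2R,5R,10R,13E)-2,15-bis[(tert-butyldiphenylsilyl)oxy]-7-methoxylabda-7,13-dien-9-ol (C9 epimers) | CC(C)(C)[Si](c1ccccc1)(c1ccccc1)OC/C=C(\C)CCC1(O[Li])C(C)=C(OC)C[C@@H]2C(C)(C)C[C@@H](O[Si](c3ccccc3)(c3ccccc3)C(C)(C)C)C[C@@]12C | intermediate
23 | (2R,5R,10R,13E)-2,15-bis[(tert-butyldiphenylsilyl)oxy]labda-8,13-dien-7-one | CC(C)(C)[Si](c1ccccc1)(c1ccccc1)OC/C=C(\C)CCC1=C(C)C(=O)C[C@@H]2C(C)(C)C[C@@H](O[Si](c3ccccc3)(c3ccccc3)C(C)(C)C)C[C@@]12C | intermediate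
24 | (2R,5R,7R,10R,13E)-2,15-bis[(tert-butyldiphenylsilyl)oxy]labda-8,13-dien-7-ol (7-OH cis to C20) | CC(C)(C)[Si](c1ccccc1)(c1ccccc1)OC/C=C(\C)CCC1=C(C)[C@H](O)C[C@@H]2C(C)(C)C[C@@H](O[Si](c3ccccc3)(c3ccccc3)C(C)(C)C)C[C@@]12C | intermediate
25 | N-[(2R,5R,7S,10R,13E)-2,15-bis[(tert-butyldiphenylsilyl)oxy]labda-8,13-dien-7-yl]-2-nitrobenzenesulfonohydrazide (C7 inverted) | CC(C)(C)[Si](c1ccccc1)(c1ccccc1)OC/C=C(\C)CCC1=C(C)[C@@H](N(N)S(=O)(=O)c3ccccc3[N+](=O)[O-])C[C@@H]2C(C)(C)C[C@@H](O[Si](c3ccccc3)(c3ccccc3)C(C)(C)C)C[C@@]12C | intermediate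
26 | (2R,5R,7S,10R,13E)-2,15-bis[(tert-butyldiphenylsilyl)oxy]-7-diazenyllabda-8,13-diene | CC(C)(C)[Si](c1ccccc1)(c1ccccc1)OC/C=C(\C)CCC1=C(C)[C@@H](N=N)C[C@@H]2C(C)(C)C[C@@H](O[Si](c3ccccc3)(c3ccccc3)C(C)(C)C)C[C@@]12C | intermediate
27 | (2R,5R,9R,10R,13E)-2,15-bis[(tert-butyldiphenylsilyl)oxy]labda-7,13-diene | CC(C)(C)[Si](c1ccccc1)(c1ccccc1)OC/C=C(\C)CC[C@@H]1C(C)=CC[C@@H]2C(C)(C)C[C@@H](O[Si](c3ccccc3)(c3ccccc3)C(C)(C)C)C[C@@]12C | intermediate
28 | (2R,5R,9R,10R,13E)-labda-7,13-diene-2,15-diol (2-OH equatorial, trans to C20) | OC/C=C(\C)CC[C@@H]1C(C)=CC[C@@H]2C(C)(C)C[C@@H](O)C[C@@]12C | intermediate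
29 | (5R,9R,10R,13E)-2-oxolabda-7,13-dien-15-al | O=C/C=C(\C)CC[C@@H]1C(C)=CC[C@@H]2C(C)(C)CC(=O)C[C@@]12C | intermediate
30 | (2S,5R,9R,10R,13E)-labda-7,13-diene-2,15-diol (2-OH axial, cis to C20) | OC/C=C(\C)CC[C@@H]1C(C)=CC[C@@H]2C(C)(C)C[C@H](O)C[C@@]12C | intermediate
31 | (2S,5R,9R,10R,13E)-labda-7,13-diene-2,15-diyl diacetate | CC(=O)OC/C=C(\C)CC[C@@H]1C(C)=CC[C@@H]2C(C)(C)C[C@H](OC(C)=O)C[C@@]12C | target

Total step count: 19 steps.
Longest linear sequence: 15 steps (steps 1–3, 5–9 and 13–19); steps 4 and 10–12 prepare the two side fragments.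

Steps most likely to fail

Step 8 (key cascade). The Michael addition joins a quaternary carbon to a carbon next to a quaternary centre and may stall. Intermolecular conjugate addition may compete, and the enolate may add through the axial orientation and give the cis ring fusion. The fallback sets out from 12 and separates the two bond formations under kinetic control. Compound 12 is converted with TMSCl, NaI and Et3N in MeCN into the more substituted silyl enol ether methyl (2E,6R)-6-[(tert-butyldiphenylsilyl)oxy]-4,4,8-trimethyl-9-[(trimethylsilyl)oxy]undeca-2,8-dienoate F1. Intramolecular Mukaiyama–Michael addition (TiCl4, CH2Cl2, −78 °C) should give keto ester 13, which is isolated. Dieckmann-type Claisen condensation (NaOMe, MeOH, reflux) then returns to the route at 14.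

Step 15 (reductive transposition). Mitsunobu activation of the hindered allylic alcohol may be slow, elimination to a diene or SN2′ attack may compete, and hydrogen transfer may lose stereospecificity. The fallback sets out from 24, which is acylated (ClCO2Me, pyridine, DMAP) to (2R,5R,7R,10R,13E)-2,15-bis[(tert-butyldiphenylsilyl)oxy]labda-8,13-dien-7-yl methyl carbonate F2. Tsuji formate reduction (Pd2(dba)3, P(n-Bu)3, HCO2NH4, dioxane, 80 °C) follows: zerovalent palladium ionises anti to the carbonate, and hydride is delivered from palladium to the more substituted terminus C9 on the face trans to C20. This should give the less substituted C7=C8 alkene and return to the route at 27.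

Step 7 (cross-metathesis). Metathesis at a vinyl group on a quaternary carbon may be too slow, so that acrylate homodimerisation and catalyst decay win. The fallback sets out from 10, which is ozonised (O3, CH2Cl2/MeOH, −78 °C; PPh3) to (4S)-4-[(tert-butyldiphenylsilyl)oxy]-2,2,6-trimethyl-7-oxononanal F3. Wittig olefination with Ph3P=CHCO2Me (toluene, 80 °C) is selective for the aldehyde over the ketone and for the E-enoate, and returns to the route at 12.

Further compounds
F1 | step 8 | methyl (2E,6R)-6-[(tert-butyldiphenylsilyl)oxy]-4,4,8-trimethyl-9-[(trimethylsilyl)oxy]undeca-2,8-dienoate | COC(=O)/C=C/C(C)(C)C[C@@H](O[Si](c1ccccc1)(c1ccccc1)C(C)(C)C)CC(C)=C(CC)O[Si](C)(C)C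
F2 | step 15 | (2R,5R,7R,10R,13E)-2,15-bis[(tert-butyldiphenylsilyl)oxy]labda-8,13-dien-7-yl methyl carbonate | CC(C)(C)[Si](c1ccccc1)(c1ccccc1)OC/C=C(\C)CCC1=C(C)[C@H](OC(=O)OC)C[C@@H]2C(C)(C)C[C@@H](O[Si](c3ccccc3)(c3ccccc3)C(C)(C)C)C[C@@]12C
F3 | step 7 | (4S)-4-[(tert-butyldiphenylsilyl)oxy]-2,2,6-trimethyl-7-oxononanal | O=CC(C)(C)C[C@@H](O[Si](c1ccccc1)(c1ccccc1)C(C)(C)C)CC(C)C(=O)CC
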